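The route rests on disconnecting the C2–C3 bond of ring B (the dihydrofuran). In the target, C2 is bonded to O1, to the C3 carbinol carbon and to a 1,1-disubstituted vinyl group, the signature of a 2-substituted allyl nucleophile that has added to an aldehyde. A copper-catalysed asymmetric borylative cyclization of an ortho-allenyloxy benzaldehyde therefore closes ring B, forms C2–C3, sets both ring stereocentres cis and leaves a vinylic C–B bond as the handle for the formylvinyl group. The precursor is the O-allenyl ether of 5-acetylsalicylaldehyde, made by propargylation and base isomerization under acetal protection. Methylation, two esterifications, an asymmetric ketone reduction and an allylic oxidation finish the synthesis.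

Key step: step 4

Assumption: (R,R)-Ph-BPE is taken to give the (2R,3R) series by analogy with intermolecular borylative allene–aldehyde couplings; if the opposite sense is found, (S,S)-Ph-BPE is used and nothing else changes.

Step 1
Reactants: 1 5-acetyl-2-hydroxybenzaldehyde; 2 propargyl bromide
Product: 3 5-acetyl-2-(prop-2-yn-1-yloxy)benzaldehyde
Conditions: K2CO3, DMF, rt
Reagents that add atoms: none
Why: Williamson etherification: K2CO3 deprotonates the phenol, made acidic by the ortho-formyl and para-acetyl groups, and the phenoxide displaces bromide from the primary propargylic halide in an SN2 reaction, while carbonate at room temperature is too weak a base to start aldol condensation between the two carbonyl groups.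

Step 2
Reactants: 3 5-acetyl-2-(prop-2-yn-1-yloxy)benzaldehyde
Product: 4 2-(dimethoxymethyl)-4-(1,1-dimethoxyethyl)-1-(prop-2-yn-1-yloxy)benzene
Conditions: HC(OMe)3, MeOH, TsOH·H2O (cat.), rt; Et3N quench
Reagents that add atoms: trimethyl orthoformate, COC(OC)OC; methanol, CO
Why: Acid-catalysed acetalization with trimethyl orthoformate as dehydrating agent converts both the aldehyde and the aryl methyl ketone into dimethyl acetals, so that the next step meets neither an electrophilic carbonyl group nor ketone α-protons that would consume the catalytic base and set off aldol condensation.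

Step 3
Reactants: 4 2-(dimethoxymethyl)-4-(1,1-dimethoxyethyl)-1-(prop-2-yn-1-yloxy)benzene
Product: 6 5-acetyl-2-(propa-1,2-dien-1-yloxy)benzaldehyde, via allenyl bis-acetal 5 (not isolated)
Conditions: KOtBu (30 mol %), THF, 0 °C to rt; aq. NaHCO3 work-up; then PPTS (cat.), acetone/H2O, rt
Reagents that add atoms: water, O
Why: Base-mediated prototropic isomerization of an aryl propargyl ether to the allenyl ether with catalytic KOtBu is standard and is stopped before the 1-propynyl ether appears, and the two dimethyl acetals are then hydrolysed by the buffered pyridinium acid in wet acetone, conditions under which acyclic acetals cleave far faster than the electron-poor aryloxyallene is protonated.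

Step 4
Reactants: 6 5-acetyl-2-(propa-1,2-dien-1-yloxy)benzaldehyde; 7 bis(pinacolato)diboron
Product: 9 1-[(2R,3R)-3-hydroxy-2-[1-(4,4,5,5-tetramethyl-1,3,2-dioxaborolan-2-yl)ethenyl]-2,3-dihydro-1-benzofuran-5-yl]ethan-1-one, via O-boryl ether 8 (not isolated)
Conditions: CuCl (5 mol %), (R,R)-Ph-BPE (6 mol %), NaOtBu (5 mol %), THF, 0 °C to rt, slow addition of 6, no protic additive; then aq. NH4Cl
Reagents that add atoms: none
Why: Proposed new method: the bisphosphine-bound copper boryl generated from CuCl, NaOtBu and 7 (copper remains univalent throughout) should add across the unsubstituted C=C of the aryloxyallene, boron going to the central carbon from the side remote from the aryloxy group and copper to CH2, and the resulting (Z)-2-boryl-3-aryloxyallylcopper should attack the ortho aldehyde through its oxygen-bearing γ-carbon in a six-membered chair, after which the copper alkoxide is turned over by 7 to the borate ester 8 that is hydrolysed on work-up. The closest known reaction types are the CuCl/chiral bisphosphine-catalysed enantioselective three-component couplings of allenes, diboron and aldehydes and the copper-catalysed borylative cyclizations of allenes tethered to ketones; untested is an allene whose bond-forming carbon carries an aryloxy group, so that an acetal-level carbon (C2) acts as the nucleophile. Ring B is closed in the 5-exo-trig mode onto the carbonyl carbon, which becomes C3. The cis relation of C2 and C3 is controlled by the Z geometry of the allylcopper, which places O1 axial and the aryl carbon C3a equatorial in the chair, and the absolute (2R,3R) configuration by the chiral bisphosphine, which selects the aldehyde face. The step needs site selectivity (γ-attack giving the five-membered ring, not α-attack giving a seven-membered ring), chemoselectivity (borylcupration of the allene before 1,2-borylation of the aldehyde, and aldehyde before acetyl) and freedom from base-induced aldol chemistry; these are secured by the ortho placement of formyl and allenyloxy groups, which lets only the aldehyde be reached intramolecularly, by the terminal allene π bond being inductively activated by the aryloxy group, and by keeping NaOtBu equimolar with CuCl.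

Step 5
Reactants: 9 1-[(2R,3R)-3-hydroxy-2-[1-(4,4,5,5-tetramethyl-1,3,2-dioxaborolan-2-yl)ethenyl]-2,3-dihydro-1-benzofuran-5-yl]ethan-1-one
Product: 10 1-[(2R,3R)-3-hydroxy-2-(prop-1-en-2-yl)-2,3-dihydro-1-benzofuran-5-yl]ethan-1-one
Conditions: MeI, Pd2(dba)3 (cat.), P(o-tol)3, K2CO3, DMF/H2O, 60 °C (sealed)
Reagents that add atoms: iodomethane, CI
Why: Suzuki–Miyaura cross-coupling of the alkenyl pinacol boronate with iodomethane, by oxidative addition of MeI to zerovalent palladium, transmetalation and reductive elimination, replaces boron by methyl with retention at the sp2 carbon and touches neither stereocentre, the free hydroxyl or the ketone.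

Step 6
Reactants: 10 1-[(2R,3R)-3-hydroxy-2-(prop-1-en-2-yl)-2,3-dihydro-1-benzofuran-5-yl]ethan-1-one
Product: 11 (2R,3R)-5-acetyl-2-(prop-1-en-2-yl)-2,3-dihydro-1-benzofuran-3-yl 3-methylbutanoate
Conditions: isovaleryl chloride, pyridine, DMAP (cat.), CH2Cl2, 0 °C to rt
Reagents that add atoms: 3-methylbutanoyl chloride, CC(C)CC(=O)Cl
Why: DMAP-catalysed O-acylation of the only hydroxyl group by the acid chloride forms the ester at oxygen without breaking the C3–O bond, so the cis (2R,3R) configuration is kept, and the weak amine base at low temperature avoids elimination to the aromatic benzofuran.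

Step 7
Reactants: 11 (2R,3R)-5-acetyl-2-(prop-1-en-2-yl)-2,3-dihydro-1-benzofuran-3-yl 3-methylbutanoate
Product: 12 (2R,3R)-5-[(1S)-1-hydroxyethyl]-2-(prop-1-en-2-yl)-2,3-dihydro-1-benzofuran-3-yl 3-methylbutanoate
Conditions: RuCl[(S,S)-TsDPEN](p-cymene) (1 mol %), HCO2H/Et3N (5:2), EtOAc, rt
Reagents that add atoms: none
Why: Noyori asymmetric transfer hydrogenation reduces the aryl methyl ketone by outer-sphere hydride transfer from the (S,S)-TsDPEN ruthenium hydride to the Re face, which for aryl methyl ketones gives the (S)-carbinol under catalyst control, and it leaves the isopropenyl group and the ester untouched, which a borane reagent would not guarantee.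

Step 8
Reactants: 12 (2R,3R)-5-[(1S)-1-hydroxyethyl]-2-(prop-1-en-2-yl)-2,3-dihydro-1-benzofuran-3-yl 3-methylbutanoate
Product: 13 (2R,3R)-5-[(1S)-1-(acetyloxy)ethyl]-2-(prop-1-en-2-yl)-2,3-dihydro-1-benzofuran-3-yl 3-methylbutanoate
Conditions: Ac2O, pyridine, DMAP (cat.), CH2Cl2, 0 °C to rt
Reagents that add atoms: acetic anhydride, CC(=O)OC(C)=O
Why: Acetylation with Ac2O under nucleophilic catalysis acylates the secondary benzylic alcohol at oxygen, so the (S) configuration is retained.

Step 9
Reactants: 13 (2R,3R)-5-[(1S)-1-(acetyloxy)ethyl]-2-(prop-1-en-2-yl)-2,3-dihydro-1-benzofuran-3-yl 3-methylbutanoate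
Product: 15 (2R,3R)-5-[(1S)-1-(acetyloxy)ethyl]-2-(3-oxoprop-1-en-2-yl)-2,3-dihydro-1-benzofuran-3-yl 3-methylbutanoate, via allylic alcohol 14 (not isolated)
Conditions: SeO2 (0.5 equiv), tBuOOH, CH2Cl2, rt; filtration and concentration; then Dess–Martin periodinane, CH2Cl2, 0 °C
Reagents that add atoms: selenium dioxide, O=[Se]=O; tert-butyl hydroperoxide, CC(C)(C)OO
Why: Allylic oxidation with SeO2 (ene reaction followed by 2,3-sigmatropic shift) attacks the methyl group of the 1,1-disubstituted alkene in preference to the allylic methine C2–H, as is usual for isopropenyl groups on 2,3-dihydrobenzofurans, and Dess–Martin oxidation converges the allylic alcohol and enal mixture on the enal without touching the esters or the three stereocentres.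

Compound list
1 | 5-acetyl-2-hydroxybenzaldehyde | CC(=O)c1ccc(O)c(C=O)c1 | starting material
2 | propargyl bromide (3-bromoprop-1-yne) | C#CCBr | starting material
3 | 5-acetyl-2-(prop-2-yn-1-yloxy)benzaldehyde | CC(=O)c1ccc(OCC#C)c(C=O)c1 | intermediate
4 | 2-(dimethoxymethyl)-4-(1,1-dimethoxyethyl)-1-(prop-2-yn-1-yloxy)benzene | COC(C)(OC)c1ccc(OCC#C)c(C(OC)OC)c1 | intermediate
5 | 2-(dimethoxymethyl)-4-(1,1-dimethoxyethyl)-1-(propa-1,2-dien-1-yloxy)benzene | COC(C)(OC)c1ccc(OC=C=C)c(C(OC)OC)c1 | intermediate
6 | 5-acetyl-2-(propa-1,2-dien-1-yloxy)benzaldehyde | CC(=O)c1ccc(OC=C=C)c(C=O)c1 | intermediate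
7 | bis(pinacolato)diboron | CC1(C)OB(OC1(C)C)B1OC(C)(C)C(C)(C)O1 | starting material
8 | 1-[(2R,3R)-2-[1-(4,4,5,5-tetramethyl-1,3,2-dioxaborolan-2-yl)ethenyl]-3-[(4,4,5,5-tetramethyl-1,3,2-dioxaborolan-2-yl)oxy]-2,3-dihydro-1-benzofuran-5-yl]ethan-1-one | C=C(B1OC(C)(C)C(C)(C)O1)[C@H]1Oc2ccc(C(C)=O)cc2[C@H]1OB1OC(C)(C)C(C)(C)O1 | intermediate
9 | 1-[(2R,3R)-3-hydroxy-2-[1-(4,4,5,5-tetramethyl-1,3,2-dioxaborolan-2-yl)ethenyl]-2,3-dihydro-1-benzofuran-5-yl]ethan-1-one | C=C(B1OC(C)(C)C(C)(C)O1)[C@H]1Oc2ccc(C(C)=O)cc2[C@H]1O | intermediate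
10 | 1-[(2R,3R)-3-hydroxy-2-(prop-1-en-2-yl)-2,3-dihydro-1-benzofuran-5-yl]ethan-1-one | C=C(C)[C@H]1Oc2ccc(C(C)=O)cc2[C@H]1O | intermediate
11 | (2R,3R)-5-acetyl-2-(prop-1-en-2-yl)-2,3-dihydro-1-benzofuran-3-yl 3-methylbutanoate | C=C(C)[C@H]1Oc2ccc(C(C)=O)cc2[C@H]1OC(=O)CC(C)C | intermediate
12 | (2R,3R)-5-[(1S)-1-hydroxyethyl]-2-(prop-1-en-2-yl)-2,3-dihydro-1-benzofuran-3-yl 3-methylbutanoate | C=C(C)[C@H]1Oc2ccc([C@H](C)O)cc2[C@H]1OC(=O)CC(C)C | intermediate
13 | (2R,3R)-5-[(1S)-1-(acetyloxy)ethyl]-2-(prop-1-en-2-yl)-2,3-dihydro-1-benzofuran-3-yl 3-methylbutanoate | C=C(C)[C@H]1Oc2ccc([C@H](C)OC(C)=O)cc2[C@H]1OC(=O)CC(C)C | intermediate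
14 | (2R,3R)-5-[(1S)-1-(acetyloxy)ethyl]-2-(3-hydroxyprop-1-en-2-yl)-2,3-dihydro-1-benzofuran-3-yl 3-methylbutanoate | C=C(CO)[C@H]1Oc2ccc([C@H](C)OC(C)=O)cc2[C@H]1OC(=O)CC(C)C | intermediate
15 | (2R,3R)-5-[(1S)-1-(acetyloxy)ethyl]-2-(3-oxoprop-1-en-2-yl)-2,3-dihydro-1-benzofuran-3-yl 3-methylbutanoate | C=C(C=O)[C@H]1Oc2ccc([C@H](C)OC(C)=O)cc2[C@H]1OC(=O)CC(C)C | target

Total step count: 9. Longest linear sequence: 9 steps (1 to 15).

Steps most likely to fail

Step 4. The copper boryl may add to the aldehyde carbonyl before it inserts the allene, the allylcopper may be protonated or close through its CH2 terminus, free alkoxide may start aldol condensation at the acetyl group, or the ligand may discriminate the aldehyde faces poorly. The fallback uses known chemistry, sets out from 1 and returns at 11, so that steps 2 to 6 are not needed. Ring B is closed through the O1–C2 bond by a phenoxide opening an epoxide.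
- Silylation of 1 (TBSCl, imidazole, DMF) gives 5-acetyl-2-[(tert-butyldimethylsilyl)oxy]benzaldehyde F1.
- A Nozaki–Hiyama–Kishi reaction with 1-bromo-2-methylprop-1-ene (CrCl2, NiCl2 cat., DMF), which adds to the aldehyde and spares the ketone, gives racemic 1-{4-[(tert-butyldimethylsilyl)oxy]-3-(1-hydroxy-3-methylbut-2-en-1-yl)phenyl}ethan-1-one F2.
- Sharpless kinetic resolution (Ti(OiPr)4, L-(+)-diisopropyl tartrate, tBuOOH 0.6 equiv, CH2Cl2, −20 °C) should consume the (R)-alcohol and leave 1-{4-[(tert-butyldimethylsilyl)oxy]-3-[(1S)-1-hydroxy-3-methylbut-2-en-1-yl]phenyl}ethan-1-one F3.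
- mCPBA (CH2Cl2, 0 °C) should epoxidise F3 under hydroxyl direction and allylic 1,3-strain control to the threo epoxy alcohol 1-{4-[(tert-butyldimethylsilyl)oxy]-3-[(R)-[(2R)-3,3-dimethyloxiran-2-yl](hydroxy)methyl]phenyl}ethan-1-one F4.
- TBAF (THF, 0 °C) frees the phenoxide, which opens the epoxide 5-exo-tet at the secondary carbon with inversion to give the cis diol 1-[(2S,3R)-3-hydroxy-2-(2-hydroxypropan-2-yl)-2,3-dihydro-1-benzofuran-5-yl]ethan-1-one F5.
- Isovaleryl chloride and pyridine acylate only the secondary hydroxyl, giving (2S,3R)-5-acetyl-2-(2-hydroxypropan-2-yl)-2,3-dihydro-1-benzofuran-3-yl 3-methylbutanoate F6.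
- Dehydration of the tertiary alcohol with the Burgess reagent (benzene, 50 °C) gives 11.

Step 3. The allenyl ether may isomerize further to the 1-propynyl ether, or it may be hydrated or cleaved by the acid needed to hydrolyse the acetals. The fallback sets out from 3 and returns at 6, replacing steps 2 and 3. The carbonyl groups are masked by reduction, so no acid is needed once the allene is in place.
- NaBH4 (MeOH, 0 °C) gives the diol 1-[3-(hydroxymethyl)-4-(prop-2-yn-1-yloxy)phenyl]ethan-1-ol F7, racemic at the carbinol, which is of no consequence.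
- KOtBu (2.5 equiv, THF, rt) isomerises the dialkoxide to 1-[3-(hydroxymethyl)-4-(propa-1,2-dien-1-yloxy)phenyl]ethan-1-ol F8.
- Activated MnO2 (CH2Cl2, rt) oxidises both benzylic alcohols under neutral conditions to 6.

Step 9. The ene reaction may abstract the C2 methine hydrogen, the warm acidic medium may eliminate isovaleric acid to give the aromatic benzofuran, or the enal may over-oxidise or polymerise. The fallback sets out from 13 and returns at 15. C–H functionalization and oxidation are separated.
- Selenium-catalysed ene-type allylic chlorination (N-chlorosuccinimide, PhSeCl cat., CH2Cl2, rt) gives the transposed allylic chloride (2R,3R)-5-[(1S)-1-(acetyloxy)ethyl]-2-(3-chloroprop-1-en-2-yl)-2,3-dihydro-1-benzofuran-3-yl 3-methylbutanoate F9.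
- A Ganem oxidation (trimethylamine N-oxide, DMSO, rt) converts the primary allylic chloride into the enal 15.

Further compounds
F1 | step 4 | 5-acetyl-2-[(tert-butyldimethylsilyl)oxy]benzaldehyde | CC(=O)c1ccc(O[Si](C)(C)C(C)(C)C)c(C=O)c1
F2 | step 4 | rac-1-{4-[(tert-butyldimethylsilyl)oxy]-3-(1-hydroxy-3-methylbut-2-en-1-yl)phenyl}ethan-1-one | CC(=O)c1ccc(O[Si](C)(C)C(C)(C)C)c(C(O)C=C(C)C)c1
F3 | step 4 | 1-{4-[(tert-butyldimethylsilyl)oxy]-3-[(1S)-1-hydroxy-3-methylbut-2-en-1-yl]phenyl}ethan-1-one | CC(C)=C[C@H](O)c1cc(C(C)=O)ccc1O[Si](C)(C)C(C)(C)C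
F4 | step 4 | 1-{4-[(tert-butyldimethylsilyl)oxy]-3-[(R)-[(2R)-3,3-dimethyloxiran-2-yl](hydroxy)methyl]phenyl}ethan-1-one | CC1(C)O[C@@H]1[C@H](O)c1cc(C(C)=O)ccc1O[Si](C)(C)C(C)(C)C
F5 | step 4 | 1-[(2S,3R)-3-hydroxy-2-(2-hydroxypropan-2-yl)-2,3-dihydro-1-benzofuran-5-yl]ethan-1-one | CC(C)(O)[C@H]1Oc2ccc(C(C)=O)cc2[C@H]1O
F6 | step 4 | (2S,3R)-5-acetyl-2-(2-hydroxypropan-2-yl)-2,3-dihydro-1-benzofuran-3-yl 3-methylbutanoate | CC(C)(O)[C@H]1Oc2ccc(C(C)=O)cc2[C@H]1OC(=O)CC(C)C
F7 | step 3 | 1-[3-(hydroxymethyl)-4-(prop-2-yn-1-yloxy)phenyl]ethan-1-ol (racemic) | CC(O)c1ccc(OCC#C)c(CO)c1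
F8 | step 3 | 1-[3-(hydroxymethyl)-4-(propa-1,2-dien-1-yloxy)phenyl]ethan-1-ol (racemic) | CC(O)c1ccc(OC=C=C)c(CO)c1
F9 | step 9 | (2R,3R)-5-[(1S)-1-(acetyloxy)ethyl]-2-(3-chloroprop-1-en-2-yl)-2,3-dihydro-1-benzofuran-3-yl 3-methylbutanoate | C=C(CCl)[C@H]1Oc2ccc([C@H](C)OC(C)=O)cc2[C@H]1OC(=O)CC(C)C
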